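**Plan**

- Retrosynthesis: the C6–prenyl bond is cut first (aromatic Claisen rearrangement, back to a 7-O-(1,1-dimethylallyl) ether of isocaviunin), then the 5-O-methyl bond, then C4–C4a of ring C (cycloacylation of a 3-aryloxy-2-arylacrylic acid), and last the vinylic O1–C2 bond, which separates 2,5-dimethoxyresorcinol (ring A) from a β-chloro-α-arylacrylate (ring B plus C2–C4).
- Forward: the ring A diol is made from 2-methoxyresorcinol by C5 borylation–oxidation, the ring B acrylate from 2,4,5-trimethoxyphenylacetic acid by formylation and chlorination; the two are joined through O1–C2, ring C is closed in step 10, and 5-O-demethylation, 7-O-propargylation, semihydrogenation and Claisen rearrangement complete the target.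
- Enabling feature: on ring A, C4a is the one unsubstituted carbon next to the ether oxygen O1 (its counterpart C8 bears the methoxy group) and it sits beside the C5 oxygen, so an acylium ion held by the O1–C2–C3 tether can close ring C at that carbon only.
- Stereochemistry: the target has no stereocentre; the only stereo-element on the way, the acrylate double-bond geometry, is equilibrated and then erased in the ring closure.

Key step: step 10

Assumption: the β-heteroatom acrylates 10–13 are written as E isomers (heteroatom trans to the carbonyl group), the arrangement expected under thermodynamic control for β-alkoxy-α-arylacrylates; any Z isomer formed alongside would be carried on unseparated, because step 10 equilibrates the geometry.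

**Route**

Step 1
Reactants: 1 2-methoxybenzene-1,3-diol (2-methoxyresorcinol)
Product: 2 2-methoxy-1,3-bis(methoxymethoxy)benzene
Conditions: NaH, MOMCl, DMF, 0 °C to rt
Reagents that add atoms: chloromethyl methyl ether, COCCl
Why: Double Williamson etherification of the two phenoxides masks both hydroxyls as base-stable acetals that tolerate the borylation, oxidation and methylation that follow.

Step 2
Reactants: 2 2-methoxy-1,3-bis(methoxymethoxy)benzene
Product: 4 4-methoxy-3,5-bis(methoxymethoxy)phenol, via aryl pinacol boronate 3 (not isolated)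
Conditions: [Ir(OMe)(cod)]2 (cat.), 4,4'-di-tert-butyl-2,2'-bipyridine, B2pin2, THF, 80 °C; evaporate; then 30% H2O2, aq. NaOH, THF, 0 °C to rt
Reagents that add atoms: hydrogen peroxide, OO (the boron of intermediate 3 comes from bis(pinacolato)diboron, CC1(C)OB(OC1(C)C)B1OC(C)(C)C(C)(C)O1, and does not stay in 4)
Why: Iridium-catalysed C–H borylation is sterically governed, so only C5, the one ring C–H without an ortho substituent, should be borylated, and alkaline peroxide oxidation of the C–B bond (boronate oxidation) then gives the phenol without touching the acetals.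

Step 3
Reactants: 4 4-methoxy-3,5-bis(methoxymethoxy)phenol
Product: 5 2,5-dimethoxy-1,3-bis(methoxymethoxy)benzene
Conditions: MeI, K2CO3, acetone, reflux
Reagents that add atoms: iodomethane, CI
Why: Williamson methylation of the single free phenol installs the methyl ether that later becomes the 5-methoxy group.

Step 4
Reactants: 5 2,5-dimethoxy-1,3-bis(methoxymethoxy)benzene
Product: 6 2,5-dimethoxybenzene-1,3-diol
Conditions: HCl (cat.), MeOH, 50 °C, degassed
Reagents that add atoms: none
Why: Acid-catalysed acetal exchange with methanol removes both methoxymethyl groups as dimethoxymethane, while aryl methyl ethers are inert to these conditions.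

Step 5
Reactants: 7 2-(2,4,5-trimethoxyphenyl)acetic acid
Product: 8 methyl 2-(2,4,5-trimethoxyphenyl)acetate
Conditions: MeOH, H2SO4 (cat.), reflux
Reagents that add atoms: methanol, CO
Why: Fischer esterification in excess methanol gives the ester needed for enolate formylation.

Step 6
Reactants: 8 methyl 2-(2,4,5-trimethoxyphenyl)acetate
Product: 9 methyl (Z)-3-hydroxy-2-(2,4,5-trimethoxyphenyl)prop-2-enoate (enol form of the α-formyl ester)
Conditions: NaH, HCO2Me, THF, 0 °C to rt; then cold dilute HCl
Reagents that add atoms: methyl formate, COC=O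
Why: Crossed Claisen condensation of the ester enolate with non-enolisable methyl formate is driven by deprotonation of the product and gives the α-formyl ester, which should rest as its hydrogen-bonded Z enol.

Step 7
Reactants: 9 methyl (Z)-3-hydroxy-2-(2,4,5-trimethoxyphenyl)prop-2-enoate
Product: 10 methyl (E)-3-chloro-2-(2,4,5-trimethoxyphenyl)prop-2-enoate
Conditions: (COCl)2, DMF (cat.), CH2Cl2, 0 °C to rt
Reagents that add atoms: oxalyl chloride, O=C(Cl)C(=O)Cl
Why: Vilsmeier-type deoxychlorination, in which the chloroiminium salt activates the enol oxygen and chloride adds to C3 and expels DMF, is the standard conversion of β-dicarbonyl enols into β-chloro enoates.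

Step 8
Reactants: 10 methyl (E)-3-chloro-2-(2,4,5-trimethoxyphenyl)prop-2-enoate; 6 2,5-dimethoxybenzene-1,3-diol
Product: 11 methyl (E)-3-(3-hydroxy-2,5-dimethoxyphenoxy)-2-(2,4,5-trimethoxyphenyl)prop-2-enoate
Conditions: 6 (3 equiv), K2CO3, DMF, 50 °C, argon; unreacted 6 recovered
Reagents that add atoms: none
Why: Nucleophilic vinylic substitution (addition–elimination), in which the phenoxide adds to C3 and chloride leaves from the stabilised ester enolate, should stop at mono-alkenylation because the symmetrical diol is in excess, with O-attack favoured for a potassium phenoxide in DMF.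

Step 9
Reactants: 11 methyl (E)-3-(3-hydroxy-2,5-dimethoxyphenoxy)-2-(2,4,5-trimethoxyphenyl)prop-2-enoate
Product: 12 (E)-3-(3-hydroxy-2,5-dimethoxyphenoxy)-2-(2,4,5-trimethoxyphenyl)prop-2-enoic acid
Conditions: LiOH·H2O, THF/MeOH/H2O, rt; then cold 1 M HCl to pH 3
Reagents that add atoms: lithium hydroxide, [Li+].[OH-]
Why: Saponification of the methyl ester is the usual way from 3-aryloxyacrylates to their acids, and brief cold acidification should leave the aryl vinyl ether intact.

Step 10
Reactants: 12 (E)-3-(3-hydroxy-2,5-dimethoxyphenoxy)-2-(2,4,5-trimethoxyphenyl)prop-2-enoic acid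
Product: 15 7-hydroxy-5,8-dimethoxy-3-(2,4,5-trimethoxyphenyl)-4H-chromen-4-one, via mixed trifluoroacetic anhydride 13 (not isolated), via 7-O-trifluoroacetyl isoflavone 14 (not isolated)
Conditions: (CF3CO)2O (3 equiv), CF3SO3H (cat.), dry CH2Cl2, 0 °C to rt; then aq. NaHCO3, THF, rt
Reagents that add atoms: none
Why: (CF3CO)2O converts the acid into mixed anhydride 13 (the phenol is trifluoroacetylated in passing), and CF3SO3H ionises it to an acylium ion whose ketene–oxocarbenium resonance form (ArO+=CH–C(Ar')=C=O) lets the C2–C3 bond rotate, so the E acid reaches the Z geometry in which the acylium carbon lies over the future C4a. Electrophilic aromatic substitution there and loss of a proton form the C4–C4a bond; the closest known reaction is the acid-mediated cyclodehydration of 3-aryloxyacrylic acids to chromones, an intramolecular Friedel–Crafts acylation. Ring C closes as a six-membered ring, formally 6-exo-dig at the acylium carbon with the C4a=C8a arene bond inside the new ring, and no stereocentre is created. The step needs acylation ortho to the ether oxygen, and the three-atom tether enforces it: of the two ortho carbons only C4a is free, it is further activated by the flanking 5-methoxy group, and ring B could be reached only through a four-membered ring. Water is excluded so that the aryl vinyl ether is not hydrolysed, and the mild bicarbonate work-up cleaves aryl trifluoroacetate 14 to the free 7-hydroxyl.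

Step 11
Reactants: 15 7-hydroxy-5,8-dimethoxy-3-(2,4,5-trimethoxyphenyl)-4H-chromen-4-one
Product: 16 5,7-dihydroxy-8-methoxy-3-(2,4,5-trimethoxyphenyl)-4H-chromen-4-one (isocaviunin)
Conditions: BCl3 (3 equiv), CH2Cl2, –78 °C to 0 °C; then H2O
Reagents that add atoms: none
Why: Chelation-controlled ether cleavage: BCl3 bridges the C4 carbonyl and the peri 5-methoxy oxygen and chloride removes that methyl group, whereas the 8-methoxy and the three ring B methoxy groups cannot form the six-membered chelate and should remain.

Step 12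
Reactants: 16 5,7-dihydroxy-8-methoxy-3-(2,4,5-trimethoxyphenyl)-4H-chromen-4-one; 17 3-chloro-3-methylbut-1-yne
Product: 18 5-hydroxy-8-methoxy-7-[(2-methylbut-3-yn-2-yl)oxy]-3-(2,4,5-trimethoxyphenyl)-4H-chromen-4-one
Conditions: K2CO3, KI (cat.), CuI (cat.), acetone, 55 °C
Reagents that add atoms: none
Why: Copper-assisted propargylic O-alkylation (a Williamson-type etherification through the copper acetylide) should take place at the more acidic 7-hydroxyl, since the 5-hydroxyl is held in a hydrogen bond to the C4 carbonyl.

Step 13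
Reactants: 18 5-hydroxy-8-methoxy-7-[(2-methylbut-3-yn-2-yl)oxy]-3-(2,4,5-trimethoxyphenyl)-4H-chromen-4-one
Product: 19 5-hydroxy-8-methoxy-7-[(2-methylbut-3-en-2-yl)oxy]-3-(2,4,5-trimethoxyphenyl)-4H-chromen-4-one
Conditions: H2 (1 atm), Pd/CaCO3 poisoned with Pb(OAc)2, quinoline, EtOAc, rt
Reagents that add atoms: none
Why: Lindlar reduction on the lead-poisoned palladium catalyst adds one equivalent of hydrogen to the terminal alkyne and stops at the alkene, leaving the chromone C2=C3 bond untouched.

Step 14
Reactants: 19 5-hydroxy-8-methoxy-7-[(2-methylbut-3-en-2-yl)oxy]-3-(2,4,5-trimethoxyphenyl)-4H-chromen-4-one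
Product: 20 5,7-dihydroxy-8-methoxy-6-(3-methylbut-2-en-1-yl)-3-(2,4,5-trimethoxyphenyl)-4H-chromen-4-one (6-prenylisocaviunin)
Conditions: N,N-diethylaniline, 130 °C, argon
Reagents that add atoms: none
Why: Aromatic Claisen rearrangement: the [3,3]-sigmatropic shift of the 1,1-dimethylallyl ether delivers the allyl terminus to C6, the only free ortho carbon (C8 carries the methoxy group), with allylic transposition to the 3-methylbut-2-enyl group, and tautomerisation restores the 7-hydroxyl.

**Compound list**

1 | 2-methoxybenzene-1,3-diol (2-methoxyresorcinol) | COc1c(O)cccc1O | starting material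
2 | 2-methoxy-1,3-bis(methoxymethoxy)benzene | COCOc1cccc(OCOC)c1OC | intermediate
3 | 2-[4-methoxy-3,5-bis(methoxymethoxy)phenyl]-4,4,5,5-tetramethyl-1,3,2-dioxaborolane | COCOc1cc(B2OC(C)(C)C(C)(C)O2)cc(OCOC)c1OC | intermediate (not isolated)
4 | 4-methoxy-3,5-bis(methoxymethoxy)phenol | COCOc1cc(O)cc(OCOC)c1OC | intermediate
5 | 2,5-dimethoxy-1,3-bis(methoxymethoxy)benzene | COCOc1cc(OC)cc(OCOC)c1OC | intermediate
6 | 2,5-dimethoxybenzene-1,3-diol | COc1cc(O)c(OC)c(O)c1 | intermediate
7 | 2-(2,4,5-trimethoxyphenyl)acetic acid | COc1cc(OC)c(CC(=O)O)cc1OC | starting material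
8 | methyl 2-(2,4,5-trimethoxyphenyl)acetate | COC(=O)Cc1cc(OC)c(OC)cc1OC | intermediate
9 | methyl (Z)-3-hydroxy-2-(2,4,5-trimethoxyphenyl)prop-2-enoate | COC(=O)/C(=C\O)c1cc(OC)c(OC)cc1OC | intermediate
10 | methyl (E)-3-chloro-2-(2,4,5-trimethoxyphenyl)prop-2-enoate | COC(=O)/C(=C/Cl)c1cc(OC)c(OC)cc1OC | intermediate
11 | methyl (E)-3-(3-hydroxy-2,5-dimethoxyphenoxy)-2-(2,4,5-trimethoxyphenyl)prop-2-enoate | COC(=O)/C(=C/Oc1cc(OC)cc(O)c1OC)c1cc(OC)c(OC)cc1OC | intermediate
12 | (E)-3-(3-hydroxy-2,5-dimethoxyphenoxy)-2-(2,4,5-trimethoxyphenyl)prop-2-enoic acid | OC(=O)/C(=C/Oc1cc(OC)cc(O)c1OC)c1cc(OC)c(OC)cc1OC | intermediate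
13 | trifluoroacetic (E)-3-[2,5-dimethoxy-3-(trifluoroacetoxy)phenoxy]-2-(2,4,5-trimethoxyphenyl)prop-2-enoic anhydride | O=C(OC(=O)C(F)(F)F)/C(=C/Oc1cc(OC)cc(OC(=O)C(F)(F)F)c1OC)c1cc(OC)c(OC)cc1OC | intermediate (not isolated)
14 | 5,8-dimethoxy-4-oxo-3-(2,4,5-trimethoxyphenyl)-4H-chromen-7-yl trifluoroacetate | O=c1c(-c3cc(OC)c(OC)cc3OC)coc2c(OC)c(OC(=O)C(F)(F)F)cc(OC)c12 | intermediate (not isolated)
15 | 7-hydroxy-5,8-dimethoxy-3-(2,4,5-trimethoxyphenyl)-4H-chromen-4-one | O=c1c(-c3cc(OC)c(OC)cc3OC)coc2c(OC)c(O)cc(OC)c12 | intermediate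
16 | 5,7-dihydroxy-8-methoxy-3-(2,4,5-trimethoxyphenyl)-4H-chromen-4-one (isocaviunin) | COc1cc(OC)c(-c2coc3c(OC)c(O)cc(O)c3c2=O)cc1OC | intermediate
17 | 3-chloro-3-methylbut-1-yne | CC(C)(Cl)C#C | starting material
18 | 5-hydroxy-8-methoxy-7-[(2-methylbut-3-yn-2-yl)oxy]-3-(2,4,5-trimethoxyphenyl)-4H-chromen-4-one | COc1cc(OC)c(-c2coc3c(OC)c(OC(C)(C)C#C)cc(O)c3c2=O)cc1OC | intermediate
19 | 5-hydroxy-8-methoxy-7-[(2-methylbut-3-en-2-yl)oxy]-3-(2,4,5-trimethoxyphenyl)-4H-chromen-4-one | COc1cc(OC)c(-c2coc3c(OC)c(OC(C)(C)C=C)cc(O)c3c2=O)cc1OC | intermediate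
20 | 5,7-dihydroxy-8-methoxy-6-(3-methylbut-2-en-1-yl)-3-(2,4,5-trimethoxyphenyl)-4H-chromen-4-one (6-prenylisocaviunin) | COc1cc(OC)c(-c2coc3c(OC)c(O)c(CC=C(C)C)c(O)c3c2=O)cc1OC | target

**Step count**

Total: 14 steps. Longest linear sequence: 11 steps (steps 1, 2, 3, 4, 8, 9, 10, 11, 12, 13, 14, from 1 to 20); steps 5–7 form the three-step side branch to 10.

**Steps most likely to fail**

1. Step 10. The activated acid may be lost before it closes: (CF3CO)2O could trifluoroacetylate ring B at its two free positions or ring A before closure, traces of water could hydrolyse the aryl vinyl ether, or rotation to the Z geometry could be slower than these side reactions. The fallback sets out from 6 and 7 and comes back at 15, building ring C in the opposite order. Friedel–Crafts acylation of diol 6 with acid 7 in BF3·OEt2 at 85 °C should occur at one of the two equivalent carbons between a hydroxyl and the 5-methoxy group, giving the deoxybenzoin 1-(2,4-dihydroxy-3,6-dimethoxyphenyl)-2-(2,4,5-trimethoxyphenyl)ethan-1-one F1. Treating it with DMF, BF3·OEt2 and CH3SO2Cl at 50–80 °C introduces C2 from DMF at the benzylic methylene and closes the pyranone through the single ortho hydroxyl, giving 15.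

2. Step 8. The symmetrical, very electron-rich diol may be alkenylated twice, may attack through ring carbon instead of oxygen, or may react so slowly that chloride 10 is hydrolysed. The fallback sets out from 6 and comes back at 12, desymmetrising the diol before the coupling instead of during it. Monoacylation of 6 with pivaloyl chloride (1 equiv, pyridine, CH2Cl2, –20 °C, excess diol recycled) should give 3-hydroxy-2,5-dimethoxyphenyl 2,2-dimethylpropanoate F2, which has one phenoxide and a less nucleophilic ring. Vinylic substitution on 10 (K2CO3, DMF) then gives methyl (E)-3-[2,5-dimethoxy-3-(2,2-dimethylpropanoyloxy)phenoxy]-2-(2,4,5-trimethoxyphenyl)prop-2-enoate F3, and LiOH in THF/MeOH/H2O cleaves the methyl ester and the pivalate together to give acid 12.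

3. Step 14. On heating, the tertiary allyl ether may fragment back to phenol 16 with loss of isoprene, or the new prenyl group may cyclise onto a neighbouring hydroxyl to a chromane. The fallback sets out from 16 and comes back at 20, bringing in the side chain as a plain allyl group and extending it last. O-Allylation of the 7-hydroxyl (allyl bromide, K2CO3, acetone) gives 5-hydroxy-8-methoxy-7-(prop-2-en-1-yloxy)-3-(2,4,5-trimethoxyphenyl)-4H-chromen-4-one F4. Its Claisen rearrangement (N,N-diethylaniline, 190 °C) can only reach C6 and gives 5,7-dihydroxy-8-methoxy-6-(prop-2-en-1-yl)-3-(2,4,5-trimethoxyphenyl)-4H-chromen-4-one F5. Cross-metathesis of F5 with excess 2-methylbut-2-ene (second-generation Grubbs catalyst, CH2Cl2, 40 °C) under neutral conditions gives 20.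

**Further compounds**

F1 | step 10 | 1-(2,4-dihydroxy-3,6-dimethoxyphenyl)-2-(2,4,5-trimethoxyphenyl)ethan-1-one | COc1cc(OC)c(CC(=O)c2c(OC)cc(O)c(OC)c2O)cc1OC
F2 | step 8 | 3-hydroxy-2,5-dimethoxyphenyl 2,2-dimethylpropanoate | COc1cc(O)c(OC)c(OC(=O)C(C)(C)C)c1
F3 | step 8 | methyl (E)-3-[2,5-dimethoxy-3-(2,2-dimethylpropanoyloxy)phenoxy]-2-(2,4,5-trimethoxyphenyl)prop-2-enoate | COC(=O)/C(=C/Oc1cc(OC)cc(OC(=O)C(C)(C)C)c1OC)c1cc(OC)c(OC)cc1OC
F4 | step 14 | 5-hydroxy-8-methoxy-7-(prop-2-en-1-yloxy)-3-(2,4,5-trimethoxyphenyl)-4H-chromen-4-one | COc1cc(OC)c(-c2coc3c(OC)c(OCC=C)cc(O)c3c2=O)cc1OC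
F5 | step 14 | 5,7-dihydroxy-8-methoxy-6-(prop-2-en-1-yl)-3-(2,4,5-trimethoxyphenyl)-4H-chromen-4-one | COc1cc(OC)c(-c2coc3c(OC)c(O)c(CC=C)c(O)c3c2=O)cc1OC
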